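## Structural features

Xanthohumol is a chalcone: a pentasubstituted benzene (ring A, C1'–C6') is joined through a C1'–C(=O)–Cα=Cβ enone to a para-hydroxyphenyl group (ring B). Ring A is a phloroglucinol with three different oxygens: the 2'-OH is hydrogen-bonded to the ketone, the 4'-OH is free and the 6'-oxygen is a methyl ether. C3', between the two free hydroxyls, carries the prenyl group, C1' the acyl group, and only C5' carries hydrogen. There is no stereocenter; the only stereochemical element is the E enone double bond. The fragile groups are the 2'-hydroxy enone (closes to the flavanone in acid, base or heat), the prenyl group flanked by two phenols (closes to chromans in acid) and the electron-rich ring A (oxidation). The real difficulty is regiochemical: on a phloroglucinol the three oxygens and the free ring carbons are nearly equivalent, so methylation at the 6'-oxygen only, prenylation at C3' only and acylation at C1' normally have to be forced one by one. The key step exploits that the contiguous atoms C4'–C5'–C6'–C1', with the 6'-OMe and the complete cinnamoyl chain on C1', already exist as C2–C3–C4–C5, the 4-OMe and the 6-styryl enol carbon of a 4-methoxy-6-styrylpyran-2-one. C3' with its prenyl group and C2' are the α-carbon and carbonyl carbon of a 5-methylhex-4-enoate, so putting these two carbons in the place of the ring oxygen creates ring A with every substituent in its final position.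

## Logic of the disconnections

**12 to 11.** The acetal C–O bond on the ring-B oxygen is cut. Ring B must be masked because a free phenol would quench the enolate of the key step and deactivate the aldehyde in the condensation. There is no skeletal gain. The forward step must unmask briefly and mildly enough for the prenyl group and the 2'-hydroxy enone.

**11 to 8 and 4 (through 10 and 9).** The ring-A bonds C1'–C2' and C3'–C4' are cut. This removes C2' and C3' as a two-carbon unit that is the carbonyl and α-carbon of 4 (used as its enolate 9). What remains, C4'–C5'–C6'–C1' with the methoxy group and the whole enone, closes over an oxygen to the pyranone 8. The open chain 10 lies between: C3'–C4' is cut by a retro-Claisen acylation, C1'–C2' by a retro-Claisen ring closure. The gain is that ring A, its three differentiated oxygens, the prenyl position and the chalcone are all traced to two simple pieces with no aromatic substitution and no phenol differentiation. The demands are attack of 9 at the lactone carbonyl of 8 rather than at its conjugate positions, and closure of 10 in the Claisen and not the aldol sense.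

**8 to 5 and 6 (through 7).** The styryl C=C bond (the future Cα=Cβ) is cut. The 6-methyl group of 5 is vinylogously acidic, so a condensation with 6 installs ring B and the E alkene in one step from two purchased compounds. The forward step must dehydrate 7 to the E alkene without opening the lactone.

**4 to 1 and 2 (through 3).** The C2–C3 bond of 4 is cut by a retro-[3,3] shift. This places the trisubstituted alkene exactly where the prenyl group needs it and avoids enolate alkylation with a prenyl halide. The forward step needs heat, an acid catalyst and removal of ethanol.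

## Other disconnections considered

**Alternative 1:** Cut Cα=Cβ of the enone (the first idea that comes to mind). The forward key step is a Claisen–Schmidt condensation of the acetophenone 1-[2-hydroxy-6-methoxy-4-(methoxymethoxy)-3-(3-methylbut-2-enyl)phenyl]ethanone A1 with 6 to give the protected chalcone A2, then acetal removal to 12. The condensation itself is dependable, but it leaves the real problem untouched: A1 is ring A in full. It would have to be assembled on a preformed phloroglucinol ring by stepwise oxygen differentiation, O-prenylation, a Claisen rearrangement whose ortho or para course must be steered, and a selective O-methylation. That is about five linear steps before the aldol, against one ring-forming step in the chosen plan.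

**Alternative 2:** Cut C1'–C(=O) and C2'–O together. The forward key step is insertion of the aryne A5, released by fluoride from the silyl triflate A4, into the C–O bond of the acid A6: the carboxylate adds to the aryne, the aryl anion attacks the acyl group and the four-membered ring opens, which would give 11 directly. The 6'-OMe beside the triple bond should direct oxygen to C2' and the acyl group to C1' (attack distal to the inductively withdrawing methoxy group), with the prenyl flank opposing only weakly. The objection is structural: A4 is itself a pentasubstituted benzene carrying the full prenyl/methoxy/oxygen pattern. It would be reached from the symmetric resorcinol A3, one oxygen of which must be turned into a triflate only to be put back by the insertion. The aryne therefore moves the regiochemical problem and does not solve it, and the route is clearly longer.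

**Alternative 3:** Cut ring A into a four-carbon and a two-carbon piece by a Danheiser benzannulation. Thermal ring opening of the cyclobutenone A7 and a [2+2]/4π-opening/6π-closure cascade with the siloxyalkyne A8 should give the phenol A9, with the prenyl group placed between the two oxygens by the polarity of the ynol ether. Desilylation to A3 and C-acylation with a cinnamoyl donor derived from A6 would follow. This is a serious ring construction, but it delivers only the symmetric core with C1' bare. The cinnamoyl group must then be introduced by Friedel–Crafts or Fries chemistry on an acid-sensitive prenylresorcinol, where chroman and flavanone closure are to be expected on mechanistic grounds. A7 and A8 also each need their own preparation. In the chosen plan the acyl group is in place before the ring exists.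

Key step: step 3

Remark: compounds 1, 2, 5 and 6 are taken as purchased; the enolate geometry of 9 and the configuration at C2 of 10 are of no consequence, since both are erased on aromatization.

## Route

Step 1
Reactants: 1 2-methylbut-3-en-2-ol; 2 triethyl orthoacetate
Product: 4 ethyl 5-methylhex-4-enoate, via ketene acetal 3 (not isolated)
Conditions: MeC(OEt)3 (4 equiv), EtCO2H (5 mol %), 140 °C, EtOH distilled off
Reagents that add atoms: none
Why: Johnson–Claisen rearrangement: acid-catalysed exchange and loss of ethanol give ketene acetal 3, whose chair-like [3,3]-sigmatropic shift forms the C2–C3 bond and moves the alkene into the trisubstituted (prenyl) position; no stereocenter is formed.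

Step 2
Reactants: 5 4-methoxy-6-methyl-2H-pyran-2-one; 6 4-(methoxymethoxy)benzaldehyde
Product: 8 4-methoxy-6-[(E)-2-[4-(methoxymethoxy)phenyl]ethenyl]-2H-pyran-2-one, via aldol adduct 7 (not isolated)
Conditions: Mg(OMe)2 (2 equiv), MeOH, reflux; then AcOH/H2O, 0 °C
Reagents that add atoms: none
Why: Vinylogous aldol condensation, the classical entry to 6-styryl-4-methoxypyranones: Mg(OMe)2 deprotonates the 6-methyl group (activated through the ring by the lactone carbonyl), the magnesium aldolate 7 eliminates by E1cB to the conjugated E alkene under thermodynamic control, and the base-stable acetal on ring B is untouched.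

Step 3
Reactants: 4 ethyl 5-methylhex-4-enoate; 8 4-methoxy-6-[(E)-2-[4-(methoxymethoxy)phenyl]ethenyl]-2H-pyran-2-one
Product: 11 (E)-1-[2,4-dihydroxy-6-methoxy-3-(3-methylbut-2-enyl)phenyl]-3-[4-(methoxymethoxy)phenyl]prop-2-en-1-one, via lithium ester enolate 9 (not isolated), via open-chain dioxo ester 10 (not isolated)
Conditions: 4 (2.2 equiv), LiN(i-Pr)2 (2.2 equiv), THF, −78 °C; add 8, −78 to −20 °C; EtOH (5 equiv), −20 to 25 °C; AcOH, 0 °C
Reagents that add atoms: none
Why: Proposed new method: the lithium enolate 9 should add under kinetic control, guided by lithium coordination to the lactone carbonyl, to C2 of 8, and the tetrahedral adduct should collapse by expelling the ring oxygen as a vinylogous β-diketonate, which gives the open chain 10 and forms the C3'–C4' bond. The second equivalent of 9 holds 10 as its dianion until ethanol is added; proton exchange then makes available the monoanion in which chain carbon C6 (the former pyranone C5) is the nucleophile and the β-keto ester is free and electrophilic. Ring A then closes by a 6-(enolexo)-exo-trig Claisen (Dieckmann-type) condensation that forms C1'–C2', expels ethoxide and becomes irreversible on tautomerization to the phloroglucinol phenoxide. The closest known reaction types are the Fujimoto–Belleau reaction (carbon nucleophile on an enol lactone carbonyl, ring opening, reclosure through carbon), the alkoxide opening of 4-methoxypyran-2-ones at C2, and the base-mediated Claisen cyclization of 3,5,7-triketo esters to acylphloroglucinols. No stereocenter is formed, and the E alkene of 8 should be carried through because in every anionic intermediate the styryl ketone is held as an enolate and is not a Michael acceptor. The step needs site selectivity for C2 over C6 and the styryl β-carbon, which the hard chelated lithium enolate at −78 °C, the full substitution of C6 and the donor para-alkoxy group on the styrene should secure. It also needs Claisen and not aldol closure: the aldol mode (C2 onto C7) would create a quaternary carbon that cannot aromatize and is reversible, whereas the enol ether double bond C4=C5, with C3 and C6 cis as inherited from the ring, holds C6 next to the ester. Ring A's regiochemistry is thus fixed by construction: the pyranone 4-OMe becomes the 6'-OMe, the lactone carbonyl the 4'-OH, the ester carbonyl the 2'-OH and the ester α-substituent the 3'-prenyl group.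

Step 4
Reactants: 11 (E)-1-[2,4-dihydroxy-6-methoxy-3-(3-methylbut-2-enyl)phenyl]-3-[4-(methoxymethoxy)phenyl]prop-2-en-1-one
Product: 12 xanthohumol [(E)-1-[2,4-dihydroxy-6-methoxy-3-(3-methylbut-2-enyl)phenyl]-3-(4-hydroxyphenyl)prop-2-en-1-one]
Conditions: aq. HCl (3 M), MeOH, 25 °C
Reagents that add atoms: none
Why: Acid-catalysed solvolysis of the methoxymethyl ether through the oxocarbenium ion, which methanol traps as dimethoxymethane; short exposure to dilute acid at 25 °C should leave the prenyl group, the E enone and the hydrogen-bonded 2'-OH intact.

## Compound list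

1 | 2-methylbut-3-en-2-ol | CC(C)(O)C=C | starting material
2 | triethyl orthoacetate (1,1,1-triethoxyethane) | CCOC(C)(OCC)OCC | starting material
3 | 3-[(1-ethoxyethenyl)oxy]-3-methylbut-1-ene (ketene acetal) | C=C(OCC)OC(C)(C)C=C | intermediate
4 | ethyl 5-methylhex-4-enoate | CCOC(=O)CCC=C(C)C | intermediate
5 | 4-methoxy-6-methyl-2H-pyran-2-one | COC1=CC(=O)OC(C)=C1 | starting material
6 | 4-(methoxymethoxy)benzaldehyde | COCOc1ccc(C=O)cc1 | starting material
7 | 6-[2-hydroxy-2-[4-(methoxymethoxy)phenyl]ethyl]-4-methoxy-2H-pyran-2-one (racemic aldol adduct, present as its magnesium alkoxide) | COCOc1ccc(C(O)CC2=CC(OC)=CC(=O)O2)cc1 | intermediate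
8 | 4-methoxy-6-[(E)-2-[4-(methoxymethoxy)phenyl]ethenyl]-2H-pyran-2-one | COCOc1ccc(/C=C/C2=CC(OC)=CC(=O)O2)cc1 | intermediate
9 | lithium 1-ethoxy-5-methylhexa-1,4-dien-1-olate (enolate of 4, geometry immaterial) | CCOC(O[Li])=CCC=C(C)C | intermediate
10 | ethyl (4E,8E)-5-methoxy-9-[4-(methoxymethoxy)phenyl]-2-(3-methylbut-2-enyl)-3,7-dioxonona-4,8-dienoate (racemic at C2, present as its lithium enolate) | CCOC(=O)C(CC=C(C)C)C(=O)/C=C(/OC)CC(=O)/C=C/c1ccc(OCOC)cc1 | intermediate
11 | (E)-1-[2,4-dihydroxy-6-methoxy-3-(3-methylbut-2-enyl)phenyl]-3-[4-(methoxymethoxy)phenyl]prop-2-en-1-one | COc1cc(O)c(CC=C(C)C)c(O)c1C(=O)/C=C/c1ccc(OCOC)cc1 | intermediate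
12 | xanthohumol, (E)-1-[2,4-dihydroxy-6-methoxy-3-(3-methylbut-2-enyl)phenyl]-3-(4-hydroxyphenyl)prop-2-en-1-one | COc1cc(O)c(CC=C(C)C)c(O)c1C(=O)/C=C/c1ccc(O)cc1 | target

## Step count and least certain steps

Total step count: 4. Longest linear sequence: 3 steps (steps 2, 3 and 4 from 5, or steps 1, 3 and 4 from 1).

**Step 3 (key step, proposed new method).** Three processes are the most likely to go wrong.
- Misdirected attack: conjugate addition of the enolate at C6 or at the styryl β-carbon in place of acyl substitution at C2. The lactone carbonyl is a vinylogous carbonate and therefore a modest electrophile.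
- Self-condensation of the enolate, if the addition has to be warmed.
- Stalling at the open-chain dianion, or closure in the aldol sense.

The fallback uses known chemistry only, sets out from 6 and returns to the route at 12. Purchased 5-methoxybenzene-1,3-diol is protected (MOMCl, i-Pr2NEt, CH2Cl2) as 1-methoxy-3,5-bis(methoxymethoxy)benzene F1. Directed ortho-lithiation between the two acetal oxygens (n-BuLi, THF, 0 °C), transmetalation with CuI and alkylation with prenyl bromide give 5-methoxy-1,3-bis(methoxymethoxy)-2-(3-methylbut-2-enyl)benzene F2. Its two free ring positions are equivalent by symmetry, so a second directed lithiation (n-BuLi, TMEDA, THF) and quench with N-methoxy-N-methylacetamide can only give 1-[6-methoxy-2,4-bis(methoxymethoxy)-3-(3-methylbut-2-enyl)phenyl]ethanone F3. Claisen–Schmidt condensation of F3 with 6 (KOH, EtOH) gives (E)-1-[6-methoxy-2,4-bis(methoxymethoxy)-3-(3-methylbut-2-enyl)phenyl]-3-[4-(methoxymethoxy)phenyl]prop-2-en-1-one F4, and aq. HCl in MeOH removes the three acetals to give 12.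

**Step 2.** The likely failure is methanolysis of the lactone (ring opening by methoxide at C2) outrunning a slow condensation, because the donor-substituted aldehyde is a weak electrophile. The fallback sets out from 5 and 6 and returns at 8. It separates addition from elimination: LiN(i-Pr)2 (THF, −78 °C) deprotonates the 6-methyl group of 5 and the anion adds to 6 to give 7, now isolated. Acetylation (Ac2O, pyridine) gives 2-(4-methoxy-2-oxo-2H-pyran-6-yl)-1-[4-(methoxymethoxy)phenyl]ethyl acetate F5, and DBU in CH2Cl2 eliminates acetic acid by E1cB to give 8.

**Step 4.** The likely failure is acid-promoted closure of a ring-A phenol onto the protonated prenyl alkene (chroman formation) or onto the enone (flavanone formation) before acetal cleavage is complete. The fallback sets out from 5 and returns at 12. It replaces the acetal by an allyl ether that is removed without acid.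
- Purchased 4-(prop-2-enyloxy)benzaldehyde is condensed with 5 under the conditions of step 2. By way of the aldol adduct 6-[2-hydroxy-2-[4-(prop-2-enyloxy)phenyl]ethyl]-4-methoxy-2H-pyran-2-one F6 this gives 4-methoxy-6-[(E)-2-[4-(prop-2-enyloxy)phenyl]ethenyl]-2H-pyran-2-one F7.
- F7 is treated with 9 under the conditions of step 3. By way of ethyl (4E,8E)-5-methoxy-2-(3-methylbut-2-enyl)-3,7-dioxo-9-[4-(prop-2-enyloxy)phenyl]nona-4,8-dienoate F8 this gives (E)-1-[2,4-dihydroxy-6-methoxy-3-(3-methylbut-2-enyl)phenyl]-3-[4-(prop-2-enyloxy)phenyl]prop-2-en-1-one F9.
- Allyl transfer to morpholine with Pd(PPh3)4 (5 mol %, zerovalent palladium) in THF at 25 °C then gives 12 under neutral conditions.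

## Further compounds

F1 | step 3 | 1-methoxy-3,5-bis(methoxymethoxy)benzene | COCOc1cc(OC)cc(OCOC)c1
F2 | step 3 | 5-methoxy-1,3-bis(methoxymethoxy)-2-(3-methylbut-2-enyl)benzene | COCOc1cc(OC)cc(OCOC)c1CC=C(C)C
F3 | step 3 | 1-[6-methoxy-2,4-bis(methoxymethoxy)-3-(3-methylbut-2-enyl)phenyl]ethanone | COCOc1cc(OC)c(C(C)=O)c(OCOC)c1CC=C(C)C
F4 | step 3 | (E)-1-[6-methoxy-2,4-bis(methoxymethoxy)-3-(3-methylbut-2-enyl)phenyl]-3-[4-(methoxymethoxy)phenyl]prop-2-en-1-one | COCOc1ccc(/C=C/C(=O)c2c(OC)cc(OCOC)c(CC=C(C)C)c2OCOC)cc1
F5 | step 2 | 2-(4-methoxy-2-oxo-2H-pyran-6-yl)-1-[4-(methoxymethoxy)phenyl]ethyl acetate (racemic) | COCOc1ccc(C(CC2=CC(OC)=CC(=O)O2)OC(C)=O)cc1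
F6 | step 4 | 6-[2-hydroxy-2-[4-(prop-2-enyloxy)phenyl]ethyl]-4-methoxy-2H-pyran-2-one (racemic) | C=CCOc1ccc(C(O)CC2=CC(OC)=CC(=O)O2)cc1
F7 | step 4 | 4-methoxy-6-[(E)-2-[4-(prop-2-enyloxy)phenyl]ethenyl]-2H-pyran-2-one | C=CCOc1ccc(/C=C/C2=CC(OC)=CC(=O)O2)cc1
F8 | step 4 | ethyl (4E,8E)-5-methoxy-2-(3-methylbut-2-enyl)-3,7-dioxo-9-[4-(prop-2-enyloxy)phenyl]nona-4,8-dienoate (racemic at C2) | CCOC(=O)C(CC=C(C)C)C(=O)/C=C(/OC)CC(=O)/C=C/c1ccc(OCC=C)cc1
F9 | step 4 | (E)-1-[2,4-dihydroxy-6-methoxy-3-(3-methylbut-2-enyl)phenyl]-3-[4-(prop-2-enyloxy)phenyl]prop-2-en-1-one | COc1cc(O)c(CC=C(C)C)c(O)c1C(=O)/C=C/c1ccc(OCC=C)cc1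
A1 | alternative 1 | 1-[2-hydroxy-6-methoxy-4-(methoxymethoxy)-3-(3-methylbut-2-enyl)phenyl]ethanone | COCOc1cc(OC)c(C(C)=O)c(O)c1CC=C(C)C
A2 | alternative 1 | (E)-1-[2-hydroxy-6-methoxy-4-(methoxymethoxy)-3-(3-methylbut-2-enyl)phenyl]-3-[4-(methoxymethoxy)phenyl]prop-2-en-1-one | COCOc1ccc(/C=C/C(=O)c2c(OC)cc(OCOC)c(CC=C(C)C)c2O)cc1
A3 | alternative 2 | 5-methoxy-2-(3-methylbut-2-enyl)benzene-1,3-diol | COc1cc(O)c(CC=C(C)C)c(O)c1
A4 | alternative 2 | 3-methoxy-5-(methoxymethoxy)-6-(3-methylbut-2-enyl)-2-(trimethylsilyl)phenyl trifluoromethanesulfonate | COc1cc(OCOC)c(CC=C(C)C)c(OS(=O)(=O)C(F)(F)F)c1[Si](C)(C)C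
A5 | alternative 2 | 3-methoxy-5-(methoxymethoxy)-6-(3-methylbut-2-enyl)benzyne (1,2-didehydrobenzene) | COC1=CC(OCOC)=C(CC=C(C)C)C#C1
A6 | alternative 2 | (E)-3-[4-(methoxymethoxy)phenyl]prop-2-enoic acid | COCOc1ccc(/C=C/C(=O)O)cc1
A7 | alternative 3 | 3-methoxycyclobut-2-en-1-one | COC1=CC(=O)C1
A8 | alternative 3 | (5-methylhex-4-en-1-ynyloxy)tri(propan-2-yl)silane | CC(C)=CCC#CO[Si](C(C)C)(C(C)C)C(C)C
A9 | alternative 3 | 5-methoxy-2-(3-methylbut-2-enyl)-3-[tri(propan-2-yl)silyloxy]phenol | COc1cc(O)c(CC=C(C)C)c(O[Si](C(C)C)(C(C)C)C(C)C)c1
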